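**Retrosynthetic overview**
1. Side chain: the distal olefin of geranyl acetate 1 is hydrated (via 2 and 3) to the allylic diol 4; the E-olefin is bought.
2. Core: rings A, B and C and the (2S) centre are bought intact as (2S)-eriodictyol 5, so no ring is formed in the synthesis; the 7-OH is masked (6).
3. C–O bond first: Mitsunobu etherification of the catechol of 6 with 4 (via 7), then silylation of the 4'-OH, gives the 3'-O-allyl ether 8.
4. Key disconnection C2'–C1'': light-driven 1,3-shift of the allyl group from O3' to C2' (8, via dienone 9 and phenol 10), then desilylation to target 11.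

Assumption: (2S)-eriodictyol 5 is taken as the commercial natural-source single enantiomer; ring B carbons are primed and side-chain carbons double-primed.

Step 1
Reactants: 1 geranyl acetate
Product: 4 (2E)-3,7-dimethyloct-2-ene-1,7-diol, via organomercurial 2 (not isolated), via hydroxy acetate 3 (not isolated)
Conditions: Hg(OAc)2 (1.0 equiv), THF/H2O 1:1, rt, 1 h; then 3 M aq. NaOH, NaBH4, 0 °C to rt, 3 h
Reagents that add atoms: water (O)
Why: Oxymercuration–demercuration (Markovnikov hydration) is selective for the electron-rich 6,7-olefin over the 2,3-olefin deactivated by the allylic acetate, so the tertiary alcohol forms with the E-olefin untouched, and the aqueous NaOH of the demercuration saponifies the acetate in the same flask.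

Step 2
Reactants: 5 (2S)-eriodictyol
Product: 6 (2S)-7-O-triisopropylsilyl-eriodictyol
Conditions: TIPSCl (1.05 equiv), imidazole (2.2 equiv), DMF, 0 °C, 1 h
Reagents that add atoms: triisopropylsilyl chloride, CC(C)[Si](Cl)(C(C)C)C(C)C
Why: Imidazole-promoted phenol silylation follows acidity, and the 7-OH (a vinylogous acid para to the carbonyl) is the most acidic unhindered phenol while the 5-OH is locked in a hydrogen bond to C4=O; imidazole is too weak a base to open ring C, so C2 is not epimerised.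

Step 3
Reactants: 6 (2S)-7-O-triisopropylsilyl-eriodictyol; 4 (2E)-3,7-dimethyloct-2-ene-1,7-diol
Product: 8 (2S)-3'-O-[(2E)-7-hydroxy-3,7-dimethyloct-2-en-1-yl]-4'-O-tert-butyldimethylsilyl-7-O-triisopropylsilyl-eriodictyol, via phenol 7 (not isolated)
Conditions: PPh3, DIAD, THF, 0 °C to rt (6 in 1.2-fold excess); then imidazole, TBSCl, DMF, rt; silica chromatography to remove the 4'-O-alkyl regioisomer
Reagents that add atoms: tert-butyldimethylsilyl chloride, CC(C)(C)[Si](C)(C)Cl
Why: The Mitsunobu reaction activates only the primary allylic alcohol of 4 and couples it by SN2 (no allylic transposition, E-olefin kept, tertiary alcohol and chelated 5-OH inert) under near-neutral conditions that leave C2 untouched; the two catechol oxygens react to a similar extent, so the remaining phenol is capped as its TBS ether (needed in step 4) and the regioisomers are then separated.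

Step 4
Reactants: 8 (2S)-3'-O-[(2E)-7-hydroxy-3,7-dimethyloct-2-en-1-yl]-4'-O-tert-butyldimethylsilyl-7-O-triisopropylsilyl-eriodictyol
Product: 11 (2S)-2'-[(2E)-7-hydroxy-3,7-dimethyloct-2-en-1-yl]eriodictyol (target), via dienone 9 (not isolated), via silylated phenol 10 (not isolated)
Conditions: hν (254 nm, quartz flow reactor), degassed 0.1 M aq. sodium dodecyl sulfate (C12H25OSO3Na), 10 °C, to ca. 60% conversion; extraction; then TBAF/AcOH (1:1), THF, 0 °C
Reagents that add atoms: none
Why: Proposed new method: excitation of the ring B dialkoxyarene homolyses the weak allylic O3'–C1'' bond to a singlet aryloxyl/allyl radical pair that the micelle holds together, the 4'-O-silyl group blocks the hydrogen shuttle that would move the radical to O4' and leaves C2' as the only hydrogen-bearing ortho carbon, and the pair recombines there through the unhindered CH2 terminus faster than the allyl radical can rotate (E kept) or escape to ring A, after which dienone 9 tautomerises to 10 and buffered fluoride removes both silyl groups; C2 is untouched because the aryloxyl spin sits on C2', C4' and C6' and not on C1'; the closest known reaction type is the photo-Claisen 1,3-shift of simple aryl allyl ethers and its ortho-selective micellar variant, not yet shown for ortho-oxygenated aryl ethers of 5-hydroxyflavanones or for hydroxylated geranyl-type allyl groups.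

**Compound list**
1 | geranyl acetate, (2E)-3,7-dimethylocta-2,6-dien-1-yl acetate | C/C(=C\COC(C)=O)CCC=C(C)C | starting material
2 | (2E)-6-(acetoxymercurio)-7-hydroxy-3,7-dimethyloct-2-en-1-yl acetate (racemic at C6) | C/C(=C\COC(C)=O)CCC([Hg]OC(C)=O)C(C)(C)O | intermediate
3 | (2E)-7-hydroxy-3,7-dimethyloct-2-en-1-yl acetate | C/C(=C\COC(C)=O)CCCC(C)(C)O | intermediate
4 | (2E)-3,7-dimethyloct-2-ene-1,7-diol | C/C(=C\CO)CCCC(C)(C)O | intermediate
5 | (2S)-eriodictyol, (2S)-2-(3,4-dihydroxyphenyl)-5,7-dihydroxy-2,3-dihydro-4H-chromen-4-one | Oc1ccc([C@@H]2CC(=O)c3c(O)cc(O)cc3O2)cc1O | starting material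
6 | (2S)-2-(3,4-dihydroxyphenyl)-5-hydroxy-7-[(triisopropylsilyl)oxy]-2,3-dihydro-4H-chromen-4-one | Oc1ccc([C@@H]2CC(=O)c3c(O)cc(O[Si](C(C)C)(C(C)C)C(C)C)cc3O2)cc1O | intermediate
7 | (2S)-5-hydroxy-2-[4-hydroxy-3-{[(2E)-7-hydroxy-3,7-dimethyloct-2-en-1-yl]oxy}phenyl]-7-[(triisopropylsilyl)oxy]-2,3-dihydro-4H-chromen-4-one | C/C(=C\COc1cc([C@@H]2CC(=O)c3c(O)cc(O[Si](C(C)C)(C(C)C)C(C)C)cc3O2)ccc1O)CCCC(C)(C)O | intermediate
8 | (2S)-2-[4-{[tert-butyl(dimethyl)silyl]oxy}-3-{[(2E)-7-hydroxy-3,7-dimethyloct-2-en-1-yl]oxy}phenyl]-5-hydroxy-7-[(triisopropylsilyl)oxy]-2,3-dihydro-4H-chromen-4-one | C/C(=C\COc1cc([C@@H]2CC(=O)c3c(O)cc(O[Si](C(C)C)(C(C)C)C(C)C)cc3O2)ccc1O[Si](C)(C)C(C)(C)C)CCCC(C)(C)O | intermediate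
9 | (2S)-2-{4-{[tert-butyl(dimethyl)silyl]oxy}-6-[(2E)-7-hydroxy-3,7-dimethyloct-2-en-1-yl]-5-oxocyclohexa-1,3-dien-1-yl}-5-hydroxy-7-[(triisopropylsilyl)oxy]-2,3-dihydro-4H-chromen-4-one (both epimers at the ring sp3 carbon) | C/C(=C\CC1C(=O)C(O[Si](C)(C)C(C)(C)C)=CC=C1[C@@H]2CC(=O)c3c(O)cc(O[Si](C(C)C)(C(C)C)C(C)C)cc3O2)CCCC(C)(C)O | intermediate
10 | (2S)-2-{4-{[tert-butyl(dimethyl)silyl]oxy}-3-hydroxy-2-[(2E)-7-hydroxy-3,7-dimethyloct-2-en-1-yl]phenyl}-5-hydroxy-7-[(triisopropylsilyl)oxy]-2,3-dihydro-4H-chromen-4-one | C/C(=C\Cc1c([C@@H]2CC(=O)c3c(O)cc(O[Si](C(C)C)(C(C)C)C(C)C)cc3O2)ccc(O[Si](C)(C)C(C)(C)C)c1O)CCCC(C)(C)O | intermediate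
11 | (2S)-2-{3,4-dihydroxy-2-[(2E)-7-hydroxy-3,7-dimethyloct-2-en-1-yl]phenyl}-5,7-dihydroxy-2,3-dihydro-4H-chromen-4-one (CNP0201323.2) | C/C(=C\Cc1c([C@@H]2CC(=O)c3c(O)cc(O)cc3O2)ccc(O)c1O)CCCC(C)(C)O | target

**Step count**
Total step count: 4. Longest linear sequence: 3 steps (5 to 6 to 8 to 11, or 1 to 4 to 8 to 11).

**Three steps most likely to fail**

Highest risk is step 4, the proposed new photochemical 1,3-shift.
- The ring A/C aryl ketone absorbs most of the light and can take singlet energy from ring B. It then relaxes harmlessly by proton transfer along the 5-OH···O=C hydrogen bond, so the quantum yield will be low.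
- Recombination can also occur at C6' (para), at C4' (ipso) or through the tertiary allyl terminus, and radical escape gives the dealkylated phenol.
- The product 10 is an ortho-allylphenol and can photocyclise to a chroman, which is why conversion is held at about 60%.
- Fallback, known chemistry: the thermal 1,3-shift of aryl prenyl and geranyl ethers on Florisil (magnesium silicate, MgSiO3) in toluene at 80 °C, an ion-pair process instead of a radical pair. It sets out from 8 and comes back at 10, which is desilylated as in the route. It makes no new compound (F0).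

Second is step 3, where the two catechol oxygens of 6 are expected to be alkylated about 1:1. The yield of 8 is then capped near 45% and depends on separating the regioisomers; bis-alkylation is a further loss.
- Fallback: buy the regiochemistry instead. It sets out from diol 4 and comes back at target 11.
- (2S)-Hesperetin F1, whose 4'-oxygen is already blocked as the methyl ether, is silylated (TIPSCl, imidazole, DMF) to 7-O-triisopropylsilyl hesperetin F2.
- Mitsunobu coupling of F2 with 4 (PPh3, DIAD) can only give the 3'-O-ether F3.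
- Photolysis under the step 4 conditions gives, via dienone F4, the 2'-C-alkylated guaiacol F5.
- Oxidative demethylation with stabilised 2-iodoxybenzoic acid in THF gives the ortho-quinone F6, which is reduced in the same flask with aqueous Na2S2O4 to the catechol F7.
- TBAF/AcOH then gives 11.
- The price is one more step and an oxidation next to the side-chain olefin.

Third is step 2, where silylation may not stop cleanly at the 7-OH and may also touch the catechol.
- Fallback: mask the catechol first. It sets out from 5 and comes back at 6.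
- PhB(OH)2 (THF/toluene, MgSO4, rt) converts 5 into the cyclic eriodictyol 3',4'-O-phenylboronate F8, leaving the 7-OH as the only reactive phenol.
- TIPSCl/imidazole gives the 7-O-silyl boronate F9.
- Transesterification with pinacol (THF, rt) releases 6.

Further compounds
F0 | step 4 | none | none
F1 | step 3 | (2S)-hesperetin | COc1ccc([C@@H]2CC(=O)c3c(O)cc(O)cc3O2)cc1O
F2 | step 3 | (2S)-7-O-triisopropylsilyl-hesperetin | COc1ccc([C@@H]2CC(=O)c3c(O)cc(O[Si](C(C)C)(C(C)C)C(C)C)cc3O2)cc1O
F3 | step 3 | (2S)-3'-O-[(2E)-7-hydroxy-3,7-dimethyloct-2-en-1-yl]-7-O-triisopropylsilyl-hesperetin | C/C(=C\COc1cc([C@@H]2CC(=O)c3c(O)cc(O[Si](C(C)C)(C(C)C)C(C)C)cc3O2)ccc1OC)CCCC(C)(C)O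
F4 | step 3 | (2S)-5-hydroxy-2-{6-[(2E)-7-hydroxy-3,7-dimethyloct-2-en-1-yl]-4-methoxy-5-oxocyclohexa-1,3-dien-1-yl}-7-[(triisopropylsilyl)oxy]-2,3-dihydro-4H-chromen-4-one | C/C(=C\CC1C(=O)C(OC)=CC=C1[C@@H]2CC(=O)c3c(O)cc(O[Si](C(C)C)(C(C)C)C(C)C)cc3O2)CCCC(C)(C)O
F5 | step 3 | (2S)-2'-[(2E)-7-hydroxy-3,7-dimethyloct-2-en-1-yl]-7-O-triisopropylsilyl-hesperetin | C/C(=C\Cc1c([C@@H]2CC(=O)c3c(O)cc(O[Si](C(C)C)(C(C)C)C(C)C)cc3O2)ccc(OC)c1O)CCCC(C)(C)O
F6 | step 3 | (2S)-5-hydroxy-2-{6-[(2E)-7-hydroxy-3,7-dimethyloct-2-en-1-yl]-4,5-dioxocyclohexa-1,6-dien-1-yl}-7-[(triisopropylsilyl)oxy]-2,3-dihydro-4H-chromen-4-one | C/C(=C\CC1=C([C@@H]2CC(=O)c3c(O)cc(O[Si](C(C)C)(C(C)C)C(C)C)cc3O2)C=CC(=O)C1=O)CCCC(C)(C)O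
F7 | step 3 | (2S)-2'-[(2E)-7-hydroxy-3,7-dimethyloct-2-en-1-yl]-7-O-triisopropylsilyl-eriodictyol | C/C(=C\Cc1c([C@@H]2CC(=O)c3c(O)cc(O[Si](C(C)C)(C(C)C)C(C)C)cc3O2)ccc(O)c1O)CCCC(C)(C)O
F8 | step 2 | (2S)-eriodictyol 3',4'-O-phenylboronate | c1ccccc1B2Oc3ccc(cc3O2)[C@@H]4CC(=O)c5c(O)cc(O)cc5O4
F9 | step 2 | (2S)-7-O-triisopropylsilyl-eriodictyol 3',4'-O-phenylboronate | c1ccccc1B2Oc3ccc(cc3O2)[C@@H]4CC(=O)c5c(O)cc(O[Si](C(C)C)(C(C)C)C(C)C)cc5O4
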